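Readings and results are calculated from invented constants, and the scatter is random.

Single product begins at a fork: a molecule of starting material either meets partner or is lost by a second road. The noon run showed that road: single product read 18.4 % at 3.00 min and 18.0 % at 20.0 min, while starting material kept falling. I let a be the fraction of the charge of starting material still there. If the loss takes two molecules of starting material, the reciprocal of a climbs steadily, and partner adds to that climb.

| flask | starting material | partner | remark | time |
|---|---|---|---|---|
| noon | 10 mM | 0.45 equiv | run made earlier |  |
| autumn | 10 mM | 1.8 equiv | run made earlier |  |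
| spring | 20 mM | 0.90 equiv | run made earlier |  |
| flask | 10 mM | 0.900 equiv |  | 20 min |

| run | time / min | single product / % | starting material / % |
|---|---|---|---|
| noon | 0.200 | 12.6 | 56.8 |
| noon | 0.500 | 17.2 | 36.2 |
| noon | 1.33 | 17.9 | 18.6 |
| noon | 3.00 | 18.4 | 11.3 |
| noon | 8.00 | 17.8 | 4.3 |
| noon | 20.0 | 18.0 | 2.0 |
| autumn | 0.200 | 32.2 | 32.0 |
| autumn | 0.500 | 31.0 | 12.2 |
| autumn | 1.33 | 12.8 | 2.6 |
| autumn | 3.00 | 0.5 | 0.7 |
| autumn | 8.00 | 0 | 0.1 |
| autumn | 20.0 | 0.5 | 0.9 |
| spring | 0.200 | 33.1 | 29.3 |
| spring | 0.667 | 38.2 | 9.0 |
| spring | 2.00 | 35.6 | 2.3 |
| spring | 6.00 | 32.2 | 1.9 |
| spring | 20.0 | 31.5 | 1.8 |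

(each reading ± 0.5 percentage points)

- a reading or a percentage of single product counts all its forms, free or not

* time, not beyond 20 min, at which the flask holds most single product
* the amount of single product, in percent of the starting material charged, at that time
* the first time at which single product reaches 19 %, in the same percent, in min

I read the self climb from the noon tail and the whole climb from the first reading of the spring run, which has the flask's equivalents:

self climb, noon: s = 2.42 min⁻¹

whole climb, spring: h = 12.1 min⁻¹

The first setting is concentration. By hand, with two molecules in each road, doubling the charge at fixed equivalents doubles both parts, so I took the self climb in the spring run as twice noon's: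

self climb, spring: 4.84 min⁻¹

fork ratio: 1.49

This reading is the fork ratio, partner's part of the climb over the self part across that first reading, a selectivity factor, which I took as the value at the start. I assumed it held for the flask, at half the spring charge.

The second setting is equivalents. By hand the fork ratio follows them, so I scaled it to noon and autumn:

noon: reckoned 4.23 min⁻¹, read 3.80 min⁻¹

autumn: reckoned 9.64 min⁻¹, read 10.6 min⁻¹

So I expected a molecule in the flask to take partner's road at the start with chance 0.598.

The forecast, which counted “a second-order self-loss of starting material”, gave 28 % at 0.5 min and 0.13 min for the first crossing of 19 %.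

The flask gave 27.7 % at 0.670 min and reached 19 % at 0.148 min. At that best time 21.9 % of the charge stood as crystals, counted in that single product.

    starting material + partner → single product (k = 5.40 M⁻¹ s⁻¹)
    partner + single product → double product (k = 19.0 M⁻¹ s⁻¹)
    crystals ⇌ single product, rate k3*(cs3 - [single product]) while solid is left; crystals form when [single product] > cs3 (solubility = 0.580 mM, k = 3.80 s⁻¹)
    2 starting material → self-condensation product (k = 1.90 M⁻¹ s⁻¹)

The two roads started in the flask at a ratio of 1.3, against my fork ratio of 1.49. For the neighbour flask with 0.230 equiv of partner, all else as in the recipe, the fork ratio scales to 0.381, so by this reckoning partner's part at the start was less than the self part. That neighbour ended with 81.0 % self-condensation product, against 42.6 % in the flask.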